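**Strategy.** Ring A is a para-hydroquinone (C5–OH, C8–OH) fused to ring C through C4a=C8a, the enol-ether double bond of a 4-pyranone. This feature lets ring A be cut at C8–C8a back to a four-membered ring. The key step is a thermal cyclobutenone ring expansion. 4π opening to a dienylketene, 6π closure of the ketene carbon onto C8a and enolisation deliver the whole 5,8-dihydroxy-6-alkylisoflavone in one operation. The precursor is a 4-hydroxycyclobut-2-enone. Its carbinol carbon bears the 5-aryl-4-oxopyran-3-yl unit (rings C and B), and the neighbouring C3 bears the silyl-protected side chain. A cyclobutenedione monoacetal fixes this regiochemistry.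

Key step: step 13

**Remarks on the chemistry**
- The target has no stereocentre. Compounds 22, 23 and 25 are racemic, and their single stereocentre vanishes in step 13.
- A free 3-alkylcyclobutene-1,2-dione would offer the organometallic two competing carbonyl groups and an unsubstituted enone carbon. Monoacetal 10 leaves open only the carbonyl next to the alkyl-bearing carbon, so the chain can only end at C6.
- O2' is carried as a triisopropylsilyl ether and not as an acetal-type ether, so the endgame needs fluoride only. Acid able to cleave an aryl acetal could close the tertiary side-chain alcohol onto O5 (chroman) or attack the chromene.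
- After the 6π closure a single keto–enol shift (C8a–H to O8) suffices, because C5 already carries its enol hydroxyl.

**Route**

Step 1
Reactants: 1 3-methylbutane-1,3-diol
Product: 2 4-bromo-2-methylbutan-2-ol
Conditions: CBr4, PPh3, CH2Cl2, 0 °C
Reagents that add atoms: carbon tetrabromide, BrC(Br)(Br)Br
Why: The Appel bromination is selective for the primary hydroxyl because the tertiary oxyphosphonium salt cannot undergo SN2 displacement at 0 °C.

Step 2
Reactants: 2 4-bromo-2-methylbutan-2-ol
Product: 3 triethyl[(4-bromo-2-methylbutan-2-yl)oxy]silane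
Conditions: TESOTf, 2,6-lutidine, CH2Cl2, 0 °C
Reagents that add atoms: triethylsilyl trifluoromethanesulfonate, CC[Si](CC)(CC)OS(=O)(=O)C(F)(F)F
Why: Silyl triflate/lutidine silylation is the standard way to cap a hindered tertiary alcohol, and the primary bromide is inert to it.

Step 3
Reactants: 3 triethyl[(4-bromo-2-methylbutan-2-yl)oxy]silane; 4 dimethyl squarate
Product: 7 3-methoxy-4-[3-methyl-3-(triethylsilyloxy)butyl]cyclobut-3-ene-1,2-dione, via alkylmagnesium bromide 5 (not isolated), via bromomagnesium alkoxide 6 (not isolated)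
Conditions: Mg, THF, 40 °C; add to 4, THF, −78 °C; (CF3CO)2O, −78 °C; H2O
Reagents that add atoms: water, O
Why: Grignard 1,2-addition to the squarate ester, trifluoroacetylation of the racemic alkoxide and hydrolytic loss of methanol (the standard one-pot squarate-to-alkylcyclobutenedione sequence) replace one methoxy group by the chain without protic acid that would threaten the silyl ether.

Step 4
Reactants: 7 3-methoxy-4-alkylcyclobutenedione
Product: 8 3,4,4-trimethoxy-2-[3-methyl-3-(triethylsilyloxy)butyl]cyclobut-2-en-1-one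
Conditions: TMSOMe, TMSOTf (cat.), CH2Cl2, −78 to −20 °C; pyridine quench
Reagents that add atoms: methoxytrimethylsilane, CO[Si](C)(C)C
Why: Noyori acetalisation takes the ketone-like carbonyl next to the methoxy-bearing carbon because the other carbonyl is deactivated as a vinylogous ester, and the aprotic medium spares the silyl ether.

Step 5
Reactants: 8 3,4,4-trimethoxy-2-alkylcyclobutenone
Product: 10 4,4-dimethoxy-2-[3-methyl-3-(triethylsilyloxy)butyl]cyclobut-2-en-1-one, via cyclobutenol 9 (not isolated)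
Conditions: i-Bu2AlH, CH2Cl2, −78 °C; then 5% aq. oxalic acid, THF, 0 °C
Reagents that add atoms: water, O
Why: 1,2-Hydride reduction of the vinylogous ester (racemic carbinol, lost at once) and acid-triggered allylic transposition with loss of methanol (Stork–Danheiser-type carbonyl transposition) put H on the former carbonyl carbon, while the acetal survives because it ends up alpha to the new ketone.

Step 6
Reactants: 11 4-bromoresorcinol; 12 3-methylbut-2-enal
Product: 14 6-bromo-2,2-dimethyl-2H-chromen-7-ol, via ortho-quinone methide 13 (not isolated)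
Conditions: ethylenediammonium diacetate (cat.), toluene, 110 °C
Reagents that add atoms: none
Why: Knoevenagel-type condensation at the ring carbon ortho to one hydroxyl and para to the other, followed by oxa-6π electrocyclisation, builds the linear chromene, since bromine blocks one activated site and the carbon between the two hydroxyls is the more hindered one.

Step 7
Reactants: 14 6-bromo-2,2-dimethyl-2H-chromen-7-ol
Product: 15 [(6-bromo-2,2-dimethyl-2H-chromen-7-yl)oxy]tri(propan-2-yl)silane
Conditions: TIPSCl, imidazole, DMF, rt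
Reagents that add atoms: triisopropylsilyl chloride, CC(C)[Si](Cl)(C(C)C)C(C)C
Why: Imidazole-promoted phenol silylation installs a group that resists aqueous phosphate, Grignard reagents and heat but falls to fluoride.

Step 8
Reactants: 15 aryl bromide
Product: 16 {[2,2-dimethyl-6-(4,4,5,5-tetramethyl-1,3,2-dioxaborolan-2-yl)-2H-chromen-7-yl]oxy}tri(propan-2-yl)silane
Conditions: B2pin2, Pd(dppf)Cl2 (cat.), KOAc, 1,4-dioxane, 90 °C
Reagents that add atoms: bis(pinacolato)diboron, CC1(C)OB(OC1(C)C)B1OC(C)(C)C(C)(C)O1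
Why: Miyaura borylation converts the C–Br bond without an aryllithium, which could suffer an oxygen-to-carbon silyl shift from the ortho silyl ether.

Step 9
Reactants: 17 4H-pyran-4-one
Product: 19 3,5-dibromo-4H-pyran-4-one, via tetrabromide adduct 18 (not isolated)
Conditions: Br2 (2.2 equiv), CH2Cl2, 0 °C to rt; then Et3N
Reagents that add atoms: bromine, BrBr
Why: Bromine addition to each enone C=C and base-induced dehydrobromination (alpha-bromination of a vinylogous ester by addition–elimination) place bromine on both carbons flanking the carbonyl.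

Step 10
Reactants: 19 3,5-dibromo-4H-pyran-4-one (2.5 equiv); 16 boronate
Product: 20 3-bromo-5-[2,2-dimethyl-7-(triisopropylsilyloxy)-2H-chromen-6-yl]-4H-pyran-4-one
Conditions: Pd(OAc)2 (cat.), SPhos, K3PO4, toluene/H2O, 50 °C
Reagents that add atoms: none
Why: Suzuki–Miyaura coupling of an activated alkenyl bromide proceeds under mild biphasic base, and an excess of the symmetrical, more electron-poor and recoverable dibromide holds the reaction at the mono-coupling stage.

Step 11
Reactants: 20 bromo(aryl)pyranone; 10 4,4-dimethoxy-2-alkylcyclobutenone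
Product: 22 rac-3-{1-hydroxy-4,4-dimethoxy-2-[3-methyl-3-(triethylsilyloxy)butyl]cyclobut-2-en-1-yl}-5-[2,2-dimethyl-7-(triisopropylsilyloxy)-2H-chromen-6-yl]-4H-pyran-4-one, via pyranonylmagnesium chloride 21 (not isolated)
Conditions: i-PrMgCl·LiCl, THF, −40 °C; cannulate into 10, LaCl3·2LiCl, THF, −40 to −10 °C; pH 7 buffer
Reagents that add atoms: none
Why: Halogen–magnesium exchange at an sp2 C–Br bond activated by the adjacent carbonyl and the ring oxygen should outrun addition at low temperature, and LaCl3-promoted 1,2-addition to the only free carbonyl of 10 sets the carbinol centre as a racemate, which is irrelevant because it becomes sp2 C5 in step 13.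

Step 12
Reactants: 22 carbinol acetal
Product: 23 rac-4-hydroxy-4-{5-[2,2-dimethyl-7-(triisopropylsilyloxy)-2H-chromen-6-yl]-4-oxo-4H-pyran-3-yl}-3-[3-methyl-3-(triethylsilyloxy)butyl]cyclobut-2-en-1-one
Conditions: PPTS (cat.), acetone/H2O, 35 °C
Reagents that add atoms: water, O
Why: Mild acid-catalysed acetal hydrolysis runs through an allylic cyclobutenyl oxocarbenium ion now that no carbonyl flanks the acetal, under conditions that a tertiary triethylsilyl ether and an aryl triisopropylsilyl ether tolerate.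

Step 13
Reactants: 23 4-hydroxy-4-(pyranonyl)cyclobutenone
Product: 26 5,8-dihydroxy-3-[2,2-dimethyl-7-(triisopropylsilyloxy)-2H-chromen-6-yl]-6-[3-methyl-3-(triethylsilyloxy)butyl]-4H-chromen-4-one, via dienylketene 24 (not isolated), via 8a-H dienone 25 (not isolated)
Conditions: degassed toluene (0.01 M), 110 °C, Ar
Reagents that add atoms: none
Why: Proposed new method: heat opens the strained ring of 23 by conrotatory 4π electrocyclic cleavage of the C5–C8 bond, the carbinol hydroxyl rotating outward as donor groups do, so that dienylketene 24 holds the pyranone cis to the ketene. Ring A (six-membered, carbocyclic) then closes by disrotatory 6π electrocyclisation across C8=C7–C6=C5–C4a=C8a, forming C8–C8a, and one keto–enol shift of the C8a–H in dienone 25 gives the aromatic hydroquinone 26. The closest known reaction type is the Moore rearrangement of 4-aryl-, 4-heteroaryl- and 4-alkenyl-4-hydroxycyclobutenones; a 4-oxopyran-3-yl group, whose closing carbon is the electron-poor β-carbon of a vinylogous ester, has not been used, but a pericyclic closure needs no nucleophilic terminus and the pyranone gives up little aromatic stabilisation. No stereocentre is created in 26, since the racemic carbinol carbon becomes sp2 C5 and the transient C8a centre of 25 is erased by enolisation. Site selectivity lies in the substrate: C3 of the pyranone has only one neighbouring C=C (the other neighbour is C4=O), the C5–OH···O=C4 hydrogen bond favours the rotamer that presents C8a to the ketene, and the C6 position of the chain was locked in 10. Chemoselectivity rests on the silyl caps at O2' and on the side chain, which remove internal nucleophiles for the ketene, and on exclusion of air, which keeps 26 at the hydroquinone level.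

Step 14
Reactants: 26 bis-silylated 5,8-dihydroxyisoflavone
Product: 27 target
Conditions: Bu4NF, AcOH, degassed THF, 0 °C to rt, Ar
Reagents that add atoms: none
Why: Acetic-acid-buffered fluoride desilylation under argon frees the 2'-phenol and the tertiary alcohol in one operation, without acid that could cyclise the chain onto O5 and without the base and air that would oxidise the hydroquinone.

**Compound list**

1 | 3-methylbutane-1,3-diol | CC(C)(O)CCO | starting material
2 | 4-bromo-2-methylbutan-2-ol | CC(C)(O)CCBr | intermediate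
3 | triethyl[(4-bromo-2-methylbutan-2-yl)oxy]silane | CC[Si](CC)(CC)OC(C)(C)CCBr | intermediate
4 | dimethyl squarate (3,4-dimethoxycyclobut-3-ene-1,2-dione) | COC1=C(OC)C(=O)C1=O | starting material
5 | {3-methyl-3-[(triethylsilyl)oxy]butyl}magnesium bromide | CC[Si](CC)(CC)OC(C)(C)CC[Mg]Br | intermediate
6 | bromomagnesium alkoxide of rac-4-hydroxy-2,3-dimethoxy-4-[3-methyl-3-(triethylsilyloxy)butyl]cyclobut-2-en-1-one | COC1=C(OC)C(CCC(C)(C)O[Si](CC)(CC)CC)(O[Mg]Br)C1=O | intermediate
7 | 3-methoxy-4-[3-methyl-3-(triethylsilyloxy)butyl]cyclobut-3-ene-1,2-dione | COC1=C(CCC(C)(C)O[Si](CC)(CC)CC)C(=O)C1=O | intermediate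
8 | 3,4,4-trimethoxy-2-[3-methyl-3-(triethylsilyloxy)butyl]cyclobut-2-en-1-one | COC1=C(CCC(C)(C)O[Si](CC)(CC)CC)C(=O)C1(OC)OC | intermediate
9 | rac-3,4,4-trimethoxy-2-[3-methyl-3-(triethylsilyloxy)butyl]cyclobut-2-en-1-ol | COC1=C(CCC(C)(C)O[Si](CC)(CC)CC)C(O)C1(OC)OC | intermediate
10 | 4,4-dimethoxy-2-[3-methyl-3-(triethylsilyloxy)butyl]cyclobut-2-en-1-one | COC1(OC)C=C(CCC(C)(C)O[Si](CC)(CC)CC)C1=O | intermediate
11 | 4-bromoresorcinol | Oc1ccc(Br)c(O)c1 | starting material
12 | 3-methylbut-2-enal | CC(C)=CC=O | starting material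
13 | (6Z)-4-bromo-3-hydroxy-6-(3-methylbut-2-en-1-ylidene)cyclohexa-2,4-dien-1-one | CC(C)=C/C=C1/C=C(Br)C(O)=CC1=O | intermediate
14 | 6-bromo-2,2-dimethyl-2H-chromen-7-ol | CC1(C)C=Cc2cc(Br)c(O)cc2O1 | intermediate
15 | [(6-bromo-2,2-dimethyl-2H-chromen-7-yl)oxy]tri(propan-2-yl)silane | CC(C)[Si](Oc1cc2OC(C)(C)C=Cc2cc1Br)(C(C)C)C(C)C | intermediate
16 | {[2,2-dimethyl-6-(4,4,5,5-tetramethyl-1,3,2-dioxaborolan-2-yl)-2H-chromen-7-yl]oxy}tri(propan-2-yl)silane | CC(C)[Si](Oc1cc2OC(C)(C)C=Cc2cc1B3OC(C)(C)C(C)(C)O3)(C(C)C)C(C)C | intermediate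
17 | 4H-pyran-4-one | O=c1ccocc1 | starting material
18 | 2,3,5,6-tetrabromotetrahydro-4H-pyran-4-one (diastereomer mixture) | BrC1OC(Br)C(Br)C(=O)C1Br | intermediate
19 | 3,5-dibromo-4H-pyran-4-one | O=c1c(Br)cocc1Br | intermediate
20 | 3-bromo-5-[2,2-dimethyl-7-(triisopropylsilyloxy)-2H-chromen-6-yl]-4H-pyran-4-one | O=c1c(Br)cocc1-c1cc2C=CC(C)(C)Oc2cc1O[Si](C(C)C)(C(C)C)C(C)C | intermediate
21 | {5-[2,2-dimethyl-7-(triisopropylsilyloxy)-2H-chromen-6-yl]-4-oxo-4H-pyran-3-yl}magnesium chloride | O=c1c([Mg]Cl)cocc1-c1cc2C=CC(C)(C)Oc2cc1O[Si](C(C)C)(C(C)C)C(C)C | intermediate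
22 | rac-3-{1-hydroxy-4,4-dimethoxy-2-[3-methyl-3-(triethylsilyloxy)butyl]cyclobut-2-en-1-yl}-5-[2,2-dimethyl-7-(triisopropylsilyloxy)-2H-chromen-6-yl]-4H-pyran-4-one | COC1(OC)C=C(CCC(C)(C)O[Si](CC)(CC)CC)C1(O)c1cocc(-c2cc3C=CC(C)(C)Oc3cc2O[Si](C(C)C)(C(C)C)C(C)C)c1=O | intermediate
23 | rac-4-hydroxy-4-{5-[2,2-dimethyl-7-(triisopropylsilyloxy)-2H-chromen-6-yl]-4-oxo-4H-pyran-3-yl}-3-[3-methyl-3-(triethylsilyloxy)butyl]cyclobut-2-en-1-one | O=C1C=C(CCC(C)(C)O[Si](CC)(CC)CC)C1(O)c1cocc(-c2cc3C=CC(C)(C)Oc3cc2O[Si](C(C)C)(C(C)C)C(C)C)c1=O | intermediate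
24 | (E)-dienylketene, hydroxyl trans and pyranone cis to the ketene arm | O=C=C/C(CCC(C)(C)O[Si](CC)(CC)CC)=C(/O)c1cocc(-c2cc3C=CC(C)(C)Oc3cc2O[Si](C(C)C)(C(C)C)C(C)C)c1=O | intermediate
25 | rac-5-hydroxy-8a-H-chromene-4,8-dione tautomer of 26 | O=C1C=C(CCC(C)(C)O[Si](CC)(CC)CC)C(O)=C2C(=O)C(-c3cc4C=CC(C)(C)Oc4cc3O[Si](C(C)C)(C(C)C)C(C)C)=COC12 | intermediate
26 | 5,8-dihydroxy-3-[2,2-dimethyl-7-(triisopropylsilyloxy)-2H-chromen-6-yl]-6-[3-methyl-3-(triethylsilyloxy)butyl]-4H-chromen-4-one | CC[Si](CC)(CC)OC(C)(C)CCc1cc(O)c2occ(-c3cc4C=CC(C)(C)Oc4cc3O[Si](C(C)C)(C(C)C)C(C)C)c(=O)c2c1O | intermediate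
27 | 5,8-dihydroxy-3-(7-hydroxy-2,2-dimethyl-2H-chromen-6-yl)-6-(3-hydroxy-3-methylbutyl)-4H-chromen-4-one | CC(C)(O)CCc1cc(O)c2occ(-c3cc4c(cc3O)OC(C)(C)C=C4)c(=O)c2c1O | target

**Step count.** Total: 14 steps. Longest linear sequence: 9 steps (1–5, 11–14).

**Steps most likely to fail**

1. **Step 13.** The electrocyclic closure onto the electron-poor, partly aromatic pyranone terminus may be slower than reclosure of the four-membered ring. The reversibly formed ketene could then drain away through inward rotation of the hydroxyl and lactonisation, or through oligomerisation.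
 - Fallback (known chemistry; sets out from 10 and 16, comes back at 27). Ring A is grown on a furan, a documented heteroaryl partner for this ring expansion. Ring C is then built by the standard enaminone route.
 - 3-Bromofuran and n-BuLi at −78 °C give 3-furyllithium F1, which adds to 10 to give the furyl carbinol acetal F2.
 - Mild acid hydrolysis gives the 4-(3-furyl)-4-hydroxycyclobutenone F3. Heating in toluene gives the 5-alkylbenzofuran-4,7-diol F4, and TBSCl/imidazole gives the bis(silyl ether) F5.
 - Ozonolysis of the furan C2=C3 bond (O3, then Me2S) gives the formyloxy aldehyde F6. NaHCO3 in MeOH gives the salicylaldehyde F7, in which only the future O1 is free.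
 - MeMgBr gives the benzylic carbinol F8, MnO2 the ortho-hydroxyacetophenone F9, and DMF dimethyl acetal the enaminone F10. Iodine closes F10 to the 3-iodochromone F11.
 - Suzuki–Miyaura coupling of F11 with 16 gives the persilylated isoflavone F12. The conditions of step 14 convert F12 into 27.

2. **Step 11.** Bromine–magnesium exchange may be too slow, which would allow conjugate addition of the isopropyl reagent to the pyranone. Alternatively, the metallated pyranone may fragment by β-elimination of the ring oxygen before it meets 10.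
 - Fallback (sets out from 19, 10 and 16, comes back at 22). The order of bond formation is reversed.
 - Exchange is run on the symmetrical dibromide 19, whose second bromine accelerates it. This gives (5-bromo-4-oxo-4H-pyran-3-yl)magnesium chloride F13.
 - Addition of F13 to 10 gives the bromopyranonyl carbinol acetal F14. Ring B is attached only then, by Suzuki–Miyaura coupling of F14 with 16 to give 22.
 - This order also removes the need for a mono-selective coupling.

3. **Step 12.** The acid needed to ionise the four-ring acetal may also strip the tertiary triethylsilyl ether or ionise the activated carbinol.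
 - Fallback (sets out from 6 and 21, comes back at 23). The acetal is avoided altogether.
 - Quenching 6 with water gives the hydroxydimethoxycyclobutenone F15. LiAlH(O-t-Bu)3 reduces its carbonyl to the cyclobutenediol F16.
 - Brief treatment with dilute acid expels two molecules of methanol to give the 3-alkylcyclobutene-1,2-dione F17.
 - Grignard reagent 21 is added to F17 at −78 °C. The electronic bias favours the carbonyl next to the alkyl-bearing carbon, because the other carbonyl is the vinylogous partner of the alkyl donor. This gives 23 directly, and any regioisomer is removed by chromatography.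

Further compounds
F1 | step 13 | 3-furyllithium | [Li]c1ccoc1
F2 | step 13 | rac-1-(furan-3-yl)-4,4-dimethoxy-2-[3-methyl-3-(triethylsilyloxy)butyl]cyclobut-2-en-1-ol | COC1(OC)C=C(CCC(C)(C)O[Si](CC)(CC)CC)C1(O)c1ccoc1
F3 | step 13 | rac-4-(furan-3-yl)-4-hydroxy-3-[3-methyl-3-(triethylsilyloxy)butyl]cyclobut-2-en-1-one | O=C1C=C(CCC(C)(C)O[Si](CC)(CC)CC)C1(O)c1ccoc1
F4 | step 13 | 5-[3-methyl-3-(triethylsilyloxy)butyl]-1-benzofuran-4,7-diol | Oc1cc(CCC(C)(C)O[Si](CC)(CC)CC)c(O)c2ccoc12
F5 | step 13 | 4,7-bis(tert-butyldimethylsilyloxy)-5-[3-methyl-3-(triethylsilyloxy)butyl]-1-benzofuran | CC(C)(C)[Si](C)(C)Oc1cc(CCC(C)(C)O[Si](CC)(CC)CC)c(O[Si](C)(C)C(C)(C)C)c2ccoc12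
F6 | step 13 | 3,6-bis(tert-butyldimethylsilyloxy)-2-formyl-4-[3-methyl-3-(triethylsilyloxy)butyl]phenyl formate | O=COc1c(C=O)c(O[Si](C)(C)C(C)(C)C)c(CCC(C)(C)O[Si](CC)(CC)CC)cc1O[Si](C)(C)C(C)(C)C
F7 | step 13 | 3,6-bis(tert-butyldimethylsilyloxy)-2-hydroxy-5-[3-methyl-3-(triethylsilyloxy)butyl]benzaldehyde | Oc1c(C=O)c(O[Si](C)(C)C(C)(C)C)c(CCC(C)(C)O[Si](CC)(CC)CC)cc1O[Si](C)(C)C(C)(C)C
F8 | step 13 | rac-3,6-bis(tert-butyldimethylsilyloxy)-2-(1-hydroxyethyl)-4-[3-methyl-3-(triethylsilyloxy)butyl]phenol | CC(O)c1c(O)c(O[Si](C)(C)C(C)(C)C)cc(CCC(C)(C)O[Si](CC)(CC)CC)c1O[Si](C)(C)C(C)(C)C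
F9 | step 13 | 1-{3,6-bis(tert-butyldimethylsilyloxy)-2-hydroxy-5-[3-methyl-3-(triethylsilyloxy)butyl]phenyl}ethan-1-one | CC(=O)c1c(O)c(O[Si](C)(C)C(C)(C)C)cc(CCC(C)(C)O[Si](CC)(CC)CC)c1O[Si](C)(C)C(C)(C)C
F10 | step 13 | (E)-3-(dimethylamino)-1-{3,6-bis(tert-butyldimethylsilyloxy)-2-hydroxy-5-[3-methyl-3-(triethylsilyloxy)butyl]phenyl}prop-2-en-1-one | CN(C)/C=C/C(=O)c1c(O)c(O[Si](C)(C)C(C)(C)C)cc(CCC(C)(C)O[Si](CC)(CC)CC)c1O[Si](C)(C)C(C)(C)C
F11 | step 13 | 5,8-bis(tert-butyldimethylsilyloxy)-3-iodo-6-[3-methyl-3-(triethylsilyloxy)butyl]-4H-chromen-4-one | O=c1c(I)coc2c(O[Si](C)(C)C(C)(C)C)cc(CCC(C)(C)O[Si](CC)(CC)CC)c(O[Si](C)(C)C(C)(C)C)c12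
F12 | step 13 | 5,8-bis(tert-butyldimethylsilyloxy)-3-[2,2-dimethyl-7-(triisopropylsilyloxy)-2H-chromen-6-yl]-6-[3-methyl-3-(triethylsilyloxy)butyl]-4H-chromen-4-one | O=c1c(-c2cc3C=CC(C)(C)Oc3cc2O[Si](C(C)C)(C(C)C)C(C)C)coc2c(O[Si](C)(C)C(C)(C)C)cc(CCC(C)(C)O[Si](CC)(CC)CC)c(O[Si](C)(C)C(C)(C)C)c12
F13 | step 11 | (5-bromo-4-oxo-4H-pyran-3-yl)magnesium chloride | O=c1c(Br)cocc1[Mg]Cl
F14 | step 11 | rac-3-bromo-5-{1-hydroxy-4,4-dimethoxy-2-[3-methyl-3-(triethylsilyloxy)butyl]cyclobut-2-en-1-yl}-4H-pyran-4-one | COC1(OC)C=C(CCC(C)(C)O[Si](CC)(CC)CC)C1(O)c1cocc(Br)c1=O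
F15 | step 12 | rac-4-hydroxy-2,3-dimethoxy-4-[3-methyl-3-(triethylsilyloxy)butyl]cyclobut-2-en-1-one | COC1=C(OC)C(O)(CCC(C)(C)O[Si](CC)(CC)CC)C1=O
F16 | step 12 | 2,3-dimethoxy-1-[3-methyl-3-(triethylsilyloxy)butyl]cyclobut-2-ene-1,4-diol (diastereomer mixture) | COC1=C(OC)C(O)(CCC(C)(C)O[Si](CC)(CC)CC)C1O
F17 | step 12 | 3-[3-methyl-3-(triethylsilyloxy)butyl]cyclobut-3-ene-1,2-dione | O=C1C=C(CCC(C)(C)O[Si](CC)(CC)CC)C1=O
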